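Weigh these flasks by what the passing of monomer in chains into its isomer leaves standing in chains.

| setting | south-west | north-west | south-east |
|---|---|---|---|
| solid monomer | 15 mM | 15 mM | 15 mM |
| protic impurity | 1.50 mM | 1.50 mM | 1.50 mM |
| initiator | 15 µM | 15 µM | 15 µM |
| temperature | 25 °C | 85 °C | 55 °C |
| time | 2.5 d | 2.5 d | 2.5 d |

    2 growing radical → dead chain (k1 = 5 × 10⁶ M⁻¹ s⁻¹, Ea1 = 19.0 kJ mol⁻¹)
    solid monomer ⇌ free monomer, rate k2*(cs2 - [free monomer]) while solid is left; crystals form when [free monomer] > cs2 (cs2 = 9.1 mM, k2 = 3.4 × 10⁻⁴ s⁻¹)
    monomer in chains ⇌ isomer of the product (K3 = 0.19, k3 = 4.0 × 10⁻⁶ s⁻¹, Ea3 = 108 kJ mol⁻¹, ΔH3 = −39.0 kJ mol⁻¹)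
    free monomer + initiating radical → growing radical + monomer in chains (k4 = 6.1 × 10⁵ M⁻¹ s⁻¹, Ea4 = 21.0 kJ mol⁻¹)
    initiator → 2 initiating radical (k5 = 2.4 × 10⁻⁶ s⁻¹, Ea5 = 107 kJ mol⁻¹)
    protic impurity + free monomer → quenched substrate (k6 = 0.047 M⁻¹ s⁻¹, Ea6 = 55.0 kJ mol⁻¹)
    free monomer + growing radical → monomer in chains + growing radical, rate k7*[growing radical]*[free monomer] (k7 = 17000 M⁻¹ s⁻¹, Ea7 = 24.0 kJ mol⁻¹)
    (constants at 25 °C)

- where a step has two of a species, its rate is k times that concentration squared, and two are used at each turn
- solid monomer is a solid; its amount is given per volume of the solution
- the constants hold at 25 °C; other temperatures follow from the activation energies and enthalpies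
- at the start none of the solid monomer is in solution

* the flask that comes out highest in amount of monomer in chains, in percent of the solid monomer charged, or "all alike" when all lie within 1.5 percentage points (south-west / north-west / south-east / all alike)
* monomer in chains at the end, in percent of the solid monomer charged, south-west
* monomer in chains at the end, in percent of the solid monomer charged, north-west
* monomer in chains at the end, in percent of the solid monomer charged, south-east

This reckoning takes the protic impurity to spend its whole charge on free monomer, which leaves 90.0% of the solid monomer charged. Monomer in chains and isomer of the product then share that pool by their equilibrium constant, which is thermodynamic control. The pool divided by one plus the constant gives, for south-west, 75.6%. This is the split yield: the part of the solid monomer charged that stands in chains once the pool has entered chains and the isomerisation has reached equilibrium. The time to hold against the initiator is the dissolving time: at the top rate, with free monomer at zero, the charge needs 1.35 h to go into solution, and free monomer above zero slows the dissolving.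

| Flask | Temperature | Equilibrium constant | Split yield | Initiator half-life |
|---|---|---|---|---|
| south-west | 25 °C | 0.19 | 75.6% | 80.2 h |
| south-east | 55 °C | 0.0451 | 86.1% | 1.55 h |
| north-west | 85 °C | 0.0136 | 88.8% | 3.48 min |

In the south-west row the initiator half-life is longer than the dissolving time, and the isomerisation relaxes with a half-life of 0.320 d, shorter than the 2.5 d run, so the split yield applies there. The south-east row has a smaller constant and a higher split yield, but its initiator half-life exceeds the dissolving time by a factor of 1.15, which makes this the narrow point. The north-west row has the highest split yield, yet its initiator half-life is far shorter than the dissolving time. The split yield there therefore counts monomer that chains may not take up, and this reckoning gives no north-west number. It commits to south-east.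

The forecast also names south-east, with 76% for south-west, 13% for north-west and 86% for south-east. Its ground for north-west is dead-end polymerisation: “most of the monomer arrives after the radicals are gone”.

The simulation gives south-east as highest, with 75.8% in south-west, 13.5% in north-west and 86.0% in south-east, so the forecast held. South-east still holds 0.0818% free monomer at the end, which the split yield counts as having entered the pool. Set against the results, the split yield lies 0.100 percentage points from south-east and 0.20 points from south-west.

A repeat of south-west at 40 °C has a constant of 0.0894, which gives a split yield of 82.6%. That flask comes out at 82.6% in chains, with 7.39% as isomer of the product.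

The numbers of this flask are made up; what happens was integrated by code.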